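I start from the end: does free monomer run out in this flask, or does it stop at a floor?

| setting | noon | dusk | flask |
|---|---|---|---|
| free monomer | 0.20 M | 0.30 M | 0.20 M |
| protic impurity | 4 mM | 4 mM | 4.00 mM |
| initiator | 2 mM | 2 mM | 2.0 mM |
| stray impurity | 1.2 mM | 1.2 mM | 1.2 mM |
| remark | the very flask that is asked about, followed so far | run made earlier |  |
| time |  |  | 15 min |

| run | time / min | monomer in chains / % | free monomer / % |
|---|---|---|---|
| noon | 0.667 | 3.4 | 93.0 |
| noon | 2.00 | 11.1 | 87.1 |
| noon | 4.00 | 19.9 | 78.9 |
| noon | 5.00 | 22.5 | 73.6 |
| noon | 8.00 | 33.3 | 65.2 |
| dusk | 1.33 | 10.0 | 89.6 |
| dusk | 4.00 | 27.7 | 70.0 |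
| dusk | 8.00 | 43.1 | 55.5 |
| dusk | 10.0 | 49.1 | 49.6 |
| dusk | 15.0 | 59.5 | 39.4 |

(scatter of a reading: 1 percentage point)

- average number of monomer units in a chain (chains begun, living or dead) at 15 min
- part of the free monomer that has reacted at 15 min

- the average divides the monomer in chains by the number of chains begun, living and dead together
- the earlier runs do not show the number of chains; that part of a forecast is a guess

At 8.00 min the dusk run has more of its charge in chains than the noon run. In moles that is 1.94 times the noon amount, for 1.50 times the charge. So I suppose that net growth follows the excess over a fixed concentration. I also suppose both runs hold equal numbers of living ends, since their initiator and stray impurity are charged equally. As a reading, with the scatter of these two points, that puts the floor at 46.9% of the noon charge: the floor is the fraction at which free monomer stops falling (the equilibrium monomer concentration).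

Now the ladder. On the first rung, the two noon columns fall 3.60% short of the charge at 0.667 min and 1.50% short at 8.00 min. I take this shortfall for the protic impurity's worth, at one monomer each, which is 2.00% of the charge, and I place it before the first reading. On the next rung, the excess over the floor starts at 51.1% and stands at 17.8% after 8.00 min. This pseudo-first-order decay has a time of 7.59 min, so a power of ten takes 17.5 min. The asked time is 0.859 of that, so I commit to c of 46.0%.

The chains are unread. I guess them between initiator less stray impurity and the whole initiator, and take the logarithmic middle, 1.26 mM. That gives dp near 69.6, within 44.0 to 110.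

The forecast says dp 35 and c 49%, holding that “the rate is second order in monomer”. The flask gives dp 66.7 and c 47.1%.

    free monomer + initiator → living end + monomer in chains (k = 0.560 L mol⁻¹ s⁻¹)
    initiator + stray impurity → spent initiator (k = 63.0 L mol⁻¹ s⁻¹)
    protic impurity + free monomer → quenched substrate (k = 0.740 L mol⁻¹ s⁻¹)
    monomer in chains + living end → free monomer + living end, rate k4*[living end] as long as [monomer in chains] is above zero (k = 0.120 s⁻¹)
    free monomer + living end → monomer in chains + living end, rate k5*[living end]*[free monomer] (k = 1.40 L mol⁻¹ s⁻¹)

In the flask, monomer in chains is made 1.62 times as fast as it is given back at 6.40 min, and 1.23 times as fast at 15.0 min, while living end stands at 0.00135 M. The 53% of free monomer then left is 1.13 times my floor. For the neighbour flask with 0.34 M of free monomer, I keep the floor's concentration and the decay time, so the floor is 27.6% of its charge; my reckoning gives c of 62.5%, and that flask gives 63.9%.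

Readings and results are calculated for an exercise.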